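Read the added ligand as a clock that it slows, then ask what each flask's clock shows at the asked time.

| flask | left-handed substrate | right-handed substrate | coupling partner | catalyst | added ligand | remark | time |
|---|---|---|---|---|---|---|---|
| Monday's | 0.73 M | 0.73 M | 1.1 equiv (fed, over 8.0 min) | 2 mol% | 0.90 mM | run made earlier; the fed solution adds 0.25 times the starting volume |  |
| Friday's | 0.73 M | 0.73 M | 1.1 equiv (fed, over 8.0 min) | 2 mol% | 7.3 mM | run made earlier; the fed solution adds 0.25 times the starting volume |  |
| Saturday's | 0.73 M | 0.73 M | 1.1 equiv (fed, over 8.0 min) | 2 mol% | 57 mM | run made earlier; the fed solution adds 0.25 times the starting volume |  |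
| winter | 0.73 M | 0.73 M | 1.10 equiv (fed, over 8.0 min) | 2 mol% | 0.80 mM | the fed solution adds 0.25 times the starting volume | 40 min |
| noon | 0.73 M | 0.73 M | 1.10 equiv (fed, over 8.0 min) | 2 mol% | 2.5 mM | the fed solution adds 0.25 times the starting volume | 40 min |
| dusk | 0.73 M | 0.73 M | 1.10 equiv (fed, over 8.0 min) | 2 mol% | 8.0 mM | the fed solution adds 0.25 times the starting volume | 40 min |
| midnight | 0.73 M | 0.73 M | 1.10 equiv (fed, over 8.0 min) | 2 mol% | 20 mM | the fed solution adds 0.25 times the starting volume | 40 min |
| autumn | 0.73 M | 0.73 M | 1.10 equiv (fed, over 8.0 min) | 2 mol% | 60 mM | the fed solution adds 0.25 times the starting volume | 40 min |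

| run | time / min | left-handed product / % |
|---|---|---|
| Monday's | 2.50 | 3.6 |
| Monday's | 8.00 | 18.3 |
| Monday's | 12.0 | 24.2 |
| Monday's | 20.0 | 31.0 |
| Monday's | 30.0 | 33.7 |
| Friday's | 6.00 | 10.8 |
| Friday's | 12.0 | 22.4 |
| Friday's | 15.0 | 26.2 |
| Friday's | 25.0 | 31.4 |
| Friday's | 30.0 | 32.5 |
| Saturday's | 2.50 | 0.8 |
| Saturday's | 8.00 | 4.6 |
| Saturday's | 12.0 | 7.7 |
| Saturday's | 20.0 | 13.6 |
| Saturday's | 30.0 | 18.8 |

(readings scatter by 0.5 percentage points)

- catalyst is single-handed; left-handed substrate and right-handed substrate are mirror images of each other, charged as a racemate, each of them at the stated concentration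
- charges are per starting volume, the dose included; the dosed solution carries all of it
- the numbers in the tables scatter with a standard deviation of 0.5 percentage points
- "hardly changes" means that all values lie within two and a half points (for a concentration: within two and a half percent of the largest)

- amount of left-handed product at the end, in percent of the left-handed substrate and right-handed substrate together charged for winter, noon, dusk, midnight, autumn, in this order
- the course of these numbers from the first flask to the last (falls all the way / rises all the way / falls, then rises / hardly changes / rises, then falls)

First question: how much slower is Saturday's flask than Monday's? Saturday's flask reads 18.8% after 30.0 min, and Monday's reads 18.3% after 8.00 min. These are close readings, so Saturday's clock is stretched by a factor of 3.75, with Monday's small ligand charge taken as nil. Take the stretch as s = 1 + L/K_c, where L is the ligand charge. Then K_c, the clock-doubling charge, the ligand charge that makes a flask take twice as long over the same product, reads 20.7 mM.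

Second question: does the rule hold on a run not used to make it? Friday's stretch is 1.35, so its 30.0 min corresponds to 22.2 min on Monday's clock. Friday's 32.5% lies between Monday's 31.0% and 33.7%, the readings on either side of that time.

Third question: where does each new flask stand after 40 min? Winter's clock shows 38.5 min and noon's 35.7 min, both past Monday's last reading. Dusk's shows 28.9 min, just short of it. Midnight's shows 20.4 min, and straight-line reading between Monday's points gives 31.1%. Autumn's stretch is 3.89, so its clock shows 10.3 min, which gives 21.6%. The row should therefore fall from flask to flask.

The forecast gives 34.7%, 34.5%, 33.8%, 32% and 22.3%, a course that falls all the way, holding that “more ligand only delays the approach to that plateau”.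

The flasks give 35.2%, 35.0%, 34.2%, 31.5% and 22.0%, and the course falls all the way.

    coupling partner + catalyst + left-handed substrate → catalyst + left-handed product (k = 22.5 M⁻² min⁻¹)
    coupling partner + catalyst + right-handed substrate → catalyst + right-handed product (k = 8.48 M⁻² min⁻¹)
    catalyst + added ligand ⇌ idle complex, settled at all times (K = 154 M⁻¹)

The autumn flask gives 22.0% against the clock's 21.6%, and the midnight flask gives 31.5% against 31.1%. In the autumn flask at 40.0 min, 85.4% of the catalyst stands as idle complex and 42% of the coupling partner is left. Without the binding of catalyst to added ligand, the autumn flask gives 35.3% instead of 22.0%, and ten times the time adds 14 percentage points, so the binding and the short time together hold the autumn figure down. At 400 min the autumn clock shows 103 min, far past Monday's last reading, and the autumn flask holds 35.8%.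

The data are simulated on assumed constants, noise included.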